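**Plan**

- Retrosynthesis: the C4 enol is masked as its methyl ether, and the C4′=C5′ alkene is cut (cross-metathesis) into a ylidene tetronate with a terminal alkene and a bisfuran 3-methyl-1,3-diene.
- Ring A is cut at O1–C2 and contracted by a C2–C5 bond: C2 (carbonyl), C3 (methyl), C4 (oxygen) and C5 are the four contiguous carbons of a 4-hydroxy-3-methoxy-2-methylcyclobutenone derived from squaric acid, O1 being its carbinol oxygen; the C5=C1′ alkene comes from loss of AcOH.
- The cyclobutenone is cut at C5–C1′ (alkyllithium plus cyclobutenedione) and C3–CH3 (MeLi plus dimethyl squarate). The diene is cut at C5′=CH2 and C6′=C7′ (two Wittig reactions), C7′–C8′ (cyanomethylation) and the furan–CH2 bond (Negishi coupling).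
- Forward: the chiral iodide (3 steps) and the methoxy methyl cyclobutenedione (1 step) are joined; ring A, the only ring made, arises by oxidative ring expansion; the diene is built in 8 steps; metathesis joins the halves and thiolate demethylation ends the route.
- Stereochemistry: C2′ (S) from an Evans allylation with the (R)-benzyl oxazolidinone; 5Z from the elimination (side chain turned away from the C4 methoxy group); 6′E from a stabilised Wittig reaction; 4′E from the metathesis.

Key step: step 6

Remark on the chemistry: the target is taken as the (5Z,2′S,4′E,6′E) isomer encoded in the SMILES. Ring A is numbered O1, C2 (C=O), C3 (CH3), C4 (OH), C5; the side chain runs from C1′ (ylidene CH) to C9′ (CH2 on the furan).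

**Step 1**
Reactants: 1 (R)-4-benzyl-3-propanoyloxazolidin-2-one; 2 allyl bromide
Product: 4 (R)-4-benzyl-3-[(2S)-2-methylpent-4-enoyl]oxazolidin-2-one, via sodium (Z)-enolate 3 (not isolated)
Conditions: NaN(SiMe3)2, THF, −78 °C; then allyl bromide, −78 → −45 °C
Reagents that add atoms: none
Why: Evans asymmetric alkylation, in which the chelated sodium (Z)-enolate is attacked by allyl bromide on the face opposite the benzyl group, so the (R)-auxiliary should set the new α-centre as S.

**Step 2**
Reactants: 4 (R)-4-benzyl-3-[(2S)-2-methylpent-4-enoyl]oxazolidin-2-one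
Product: 5 (2S)-2-methylpent-4-en-1-ol
Conditions: LiBH4, H2O (1 equiv), Et2O, 0 °C
Reagents that add atoms: none
Why: Reductive cleavage of the imide by borohydride at the exocyclic carbonyl releases the primary alcohol without epimerisation and returns the oxazolidinone.

**Step 3**
Reactants: 5 (2S)-2-methylpent-4-en-1-ol
Product: 6 (4S)-5-iodo-4-methylpent-1-ene
Conditions: I2, PPh3, imidazole, CH2Cl2, 0 °C → rt
Reagents that add atoms: iodine, [I][I]
Why: Appel-type iodination (Garegg–Samuelsson conditions) displaces the alkoxyphosphonium group by iodide at the primary carbon, which leaves the neighbouring stereocentre untouched.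

**Step 4**
Reactants: 7 dimethyl squarate
Product: 10 3-methoxy-4-methylcyclobut-3-ene-1,2-dione, via lithium alkoxide 8 (not isolated), via trifluoroacetate 9 (not isolated)
Conditions: MeLi, THF, −78 °C; then (CF3CO)2O, −78 °C → rt; aq. NaHCO3
Reagents that add atoms: methyllithium, [Li]C; water, O
Why: 1,2-Addition of an organolithium to a squarate ester followed by acylation of the carbinol, ionisation and hydrolysis of the methoxy-stabilised cation (the established squarate 1,3-carbonyl transposition) should give the alkoxy alkyl cyclobutenedione.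

**Step 5**
Reactants: 6 (4S)-5-iodo-4-methylpent-1-ene; 10 3-methoxy-4-methylcyclobut-3-ene-1,2-dione
Product: 12 4-hydroxy-3-methoxy-2-methyl-4-[(2S)-2-methylpent-4-enyl]cyclobut-2-en-1-one (mixture of carbinol epimers), via alkyllithium 11 (not isolated)
Conditions: t-BuLi (2 equiv), Et2O–pentane, −78 °C; then cannulated into 10, THF, −78 °C; aq. NH4Cl
Reagents that add atoms: none
Why: Lithium–iodine exchange gives a 4-pentenyllithium that does not cyclise at −78 °C, and its 1,2-addition should occur at the ketone carbonyl next to the methoxy-bearing carbon, because the other carbonyl is deactivated as a vinylogous ester.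

**Step 6**
Reactants: 12 4-hydroxy-3-methoxy-2-methyl-4-[(2S)-2-methylpent-4-enyl]cyclobut-2-en-1-one
Product: 14 (5Z)-4-methoxy-3-methyl-5-[(2S)-2-methylpent-4-enylidene]furan-2(5H)-one, via acetoxy lactone 13 (not isolated)
Conditions: Pb(OAc)4 (1.3 equiv), toluene, rt; then DBU, 0 °C → rt
Reagents that add atoms: none
Why: Ligand exchange gives a tetravalent lead alkoxide of the strained carbinol, whose carbinol–acyl ring bond fragments to an unsaturated acyl radical and an enone; one-electron oxidation by lead gives the acylium ion, the new ketone oxygen (the former carbinol oxygen) closes on it, acetate traps the methoxy-stabilised oxocarbenium ion as 13, and DBU then removes AcOH. This is the known lead tetraacetate oxidative rearrangement of 4-hydroxycyclobut-2-enones to 5-acetoxy- and 5-ylidene-2(5H)-furanones. Ring A closes by O–C bond formation in a 5-exo-dig attack of the ketone oxygen on the acylium carbon, a net one-atom expansion of the four-membered ring. No stereocentre is created, since the acetal carbon of 13 becomes planar again, and C2′ lies one carbon away from every reacting atom, so both carbinol epimers of 12 converge on one product. The step needs scission of the acyl bond and not of the vinyl or alkyl bond, which ring strain, the stability of the acyl radical and the conjugation of the ketone formed all favour, and it needs elimination toward C1′, the only carbon next to C5 that carries hydrogen. The Z alkene is expected because the side chain then points toward O1 and away from the C4 methoxy group, and DBU is a base under which ylidene tetronates with such an allylic methine centre keep their configuration.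

**Step 7**
Reactants: 15 furan-3-ylmethanol
Product: 16 3-(bromomethyl)furan
Conditions: PBr3 (0.4 equiv), Et2O, 0 °C; used without storage
Reagents that add atoms: phosphorus tribromide, BrP(Br)Br
Why: Conversion of a primary heterobenzylic alcohol into its bromide through the phosphite ester and SN2 displacement by bromide.

**Step 8**
Reactants: 16 3-(bromomethyl)furan; 17 methyl 5-bromofuran-3-carboxylate
Product: 19 methyl 5-(furan-3-ylmethyl)furan-3-carboxylate, via furylmethylzinc bromide 18 (not isolated)
Conditions: Zn dust, LiCl, THF, 0 °C → rt; then 17, Pd(OAc)2 (2 mol %), SPhos (4 mol %), THF, rt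
Reagents that add atoms: none
Why: Negishi cross-coupling, in which LiCl-assisted zinc insertion gives the benzylic-type zinc reagent and zerovalent palladium (formed from the divalent acetate) inserts into the electron-poor 2-bromofuran, the ester being tolerated by the organozinc.

**Step 9**
Reactants: 19 methyl 5-(furan-3-ylmethyl)furan-3-carboxylate
Product: 20 [5-(furan-3-ylmethyl)furan-3-yl]methanol
Conditions: LiAlH4, Et2O, 0 °C
Reagents that add atoms: none
Why: Hydride reduction of an ester to the primary alcohol, which leaves the two furan rings untouched.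

**Step 10**
Reactants: 20 [5-(furan-3-ylmethyl)furan-3-yl]methanol
Product: 21 4-(bromomethyl)-2-(furan-3-ylmethyl)furan
Conditions: CBr4, PPh3, CH2Cl2, 0 °C; used crude
Reagents that add atoms: tetrabromomethane, BrC(Br)(Br)Br
Why: Appel bromination proceeds under neutral conditions, which suits the acid-sensitive difurylmethane.

**Step 11**
Reactants: 21 4-(bromomethyl)-2-(furan-3-ylmethyl)furan
Product: 22 3-[5-(furan-3-ylmethyl)furan-3-yl]propanenitrile
Conditions: CH3CN (4 equiv), n-BuLi, THF, −78 °C; then 21, −78 → −40 °C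
Reagents that add atoms: acetonitrile, CC#N
Why: SN2 alkylation of lithioacetonitrile by a reactive furylmethyl bromide, with the nucleophile in excess to suppress dialkylation.

**Step 12**
Reactants: 22 3-[5-(furan-3-ylmethyl)furan-3-yl]propanenitrile
Product: 24 3-[5-(furan-3-ylmethyl)furan-3-yl]propanal, via N-aluminio imine 23 (not isolated)
Conditions: i-Bu2AlH, CH2Cl2, −78 °C; then aq. KNaC4H4O6 (potassium sodium tartrate), rt
Reagents that add atoms: water, O
Why: Partial reduction of a nitrile by i-Bu2AlH stops at the aluminium imine at low temperature, and hydrolysis on work-up should release the aldehyde.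

**Step 13**
Reactants: 24 3-[5-(furan-3-ylmethyl)furan-3-yl]propanal
Product: 25 (2E)-5-[5-(furan-3-ylmethyl)furan-3-yl]-2-methylpent-2-enal
Conditions: Ph3P=C(CH3)CHO (1.2 equiv), toluene, 90 °C
Reagents that add atoms: 2-(triphenylphosphoranylidene)propanal, CC(C=O)=P(c1ccccc1)(c1ccccc1)c1ccccc1
Why: Wittig reaction of a stabilised ylide, which should give the (E)-trisubstituted enal (C6′=C7′) under thermodynamic control of the oxaphosphetane.

**Step 14**
Reactants: 25 (2E)-5-[5-(furan-3-ylmethyl)furan-3-yl]-2-methylpent-2-enal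
Product: 26 2-(furan-3-ylmethyl)-4-[(3E)-4-methylhexa-3,5-dienyl]furan
Conditions: Ph3PCH3Br, KOt-Bu, THF, 0 °C
Reagents that add atoms: methyltriphenylphosphonium bromide, C[P+](c1ccccc1)(c1ccccc1)c1ccccc1.[Br-]
Why: Wittig methylenation adds 1,2 to the enal and leaves the geometry of the existing trisubstituted alkene unchanged.

**Step 15**
Reactants: 14 (5Z)-4-methoxy-3-methyl-5-[(2S)-2-methylpent-4-enylidene]furan-2(5H)-one; 26 2-(furan-3-ylmethyl)-4-[(3E)-4-methylhexa-3,5-dienyl]furan
Product: 27 (5Z)-5-[(2S,4E,6E)-9-[5-(furan-3-ylmethyl)furan-3-yl]-2,6-dimethylnona-4,6-dienylidene]-4-methoxy-3-methylfuran-2(5H)-one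
Conditions: second-generation Hoveyda–Grubbs catalyst RuCl2(H2IMes)(=CH-C6H4-2-O-i-Pr) (5 mol %), CH2Cl2, 40 °C; 14 in 1.5-fold excess
Reagents that add atoms: none
Why: Olefin cross-metathesis, in which the ruthenium alkylidene exchanges only at the two monosubstituted alkenes, the trisubstituted C6′=C7′ alkene and the electron-poor ylidene being too hindered to enter the cycle, and the conjugated C4′=C5′ alkene should form as the more stable E isomer.

**Step 16**
Reactants: 27 (5Z)-5-[(2S,4E,6E)-9-[5-(furan-3-ylmethyl)furan-3-yl]-2,6-dimethylnona-4,6-dienylidene]-4-methoxy-3-methylfuran-2(5H)-one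
Product: 28 (5Z)-5-[(2S,4E,6E)-9-[5-(furan-3-ylmethyl)furan-3-yl]-2,6-dimethylnona-4,6-dienylidene]-4-hydroxy-3-methylfuran-2(5H)-one
Conditions: n-PrSLi (from n-PrSH, n-BuLi), HMPA, rt; then aq. HCl to pH 3, 0 °C
Reagents that add atoms: none
Why: SN2 demethylation of a methyl tetronate (a vinylogous methyl carbonate) by a soft thiolate in a dipolar aprotic solvent releases the stabilised tetronate anion, a method established for 5-ylidene-4-methoxy-3-methylfuranones, and the weakly basic thiolate should leave C2′ and the alkene geometries untouched.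

**Compound list**

1 | (R)-4-benzyl-3-propanoyloxazolidin-2-one | CCC(=O)N1[C@H](Cc2ccccc2)COC1=O | starting material
2 | allyl bromide | C=CCBr | starting material
3 | sodium (Z)-enolate of 1 | C/C=C(\[O-])N1[C@H](Cc2ccccc2)COC1=O.[Na+] | intermediate
4 | (R)-4-benzyl-3-[(2S)-2-methylpent-4-enoyl]oxazolidin-2-one | C=CC[C@H](C)C(=O)N1[C@H](Cc2ccccc2)COC1=O | intermediate
5 | (2S)-2-methylpent-4-en-1-ol | C=CC[C@H](C)CO | intermediate
6 | (4S)-5-iodo-4-methylpent-1-ene | C=CC[C@H](C)CI | intermediate
7 | dimethyl squarate (3,4-dimethoxycyclobut-3-ene-1,2-dione) | COC1=C(OC)C(=O)C1=O | starting material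
8 | lithium 2,3-dimethoxy-1-methyl-4-oxocyclobut-2-en-1-olate (racemic) | COC1=C(OC)C(C)([O-])C1=O.[Li+] | intermediate
9 | 2,3-dimethoxy-1-methyl-4-oxocyclobut-2-en-1-yl trifluoroacetate (racemic) | COC1=C(OC)C(C)(OC(=O)C(F)(F)F)C1=O | intermediate
10 | 3-methoxy-4-methylcyclobut-3-ene-1,2-dione | CC1=C(OC)C(=O)C1=O | intermediate
11 | [(2R)-2-methylpent-4-enyl]lithium (same spatial arrangement as 6; the descriptor changes only because CH2Li ranks below the allyl CH2) | [Li]C[C@@H](C)CC=C | intermediate
12 | 4-hydroxy-3-methoxy-2-methyl-4-[(2S)-2-methylpent-4-enyl]cyclobut-2-en-1-one (carbinol epimers) | CC1=C(OC)C(O)(C[C@@H](C)CC=C)C1=O | intermediate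
13 | 5-acetoxy-4-methoxy-3-methyl-5-[(2S)-2-methylpent-4-enyl]furan-2(5H)-one (C5 epimers) | CC1=C(OC)C(OC(C)=O)(C[C@@H](C)CC=C)OC1=O | intermediate
14 | (5Z)-4-methoxy-3-methyl-5-[(2S)-2-methylpent-4-enylidene]furan-2(5H)-one | CC1=C(OC)/C(=C/[C@@H](C)CC=C)OC1=O | intermediate
15 | furan-3-ylmethanol | OCc1ccoc1 | starting material
16 | 3-(bromomethyl)furan | BrCc1ccoc1 | intermediate
17 | methyl 5-bromofuran-3-carboxylate | COC(=O)c1coc(Br)c1 | starting material
18 | (furan-3-ylmethyl)zinc bromide | Br[Zn]Cc1ccoc1 | intermediate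
19 | methyl 5-(furan-3-ylmethyl)furan-3-carboxylate | COC(=O)c1coc(Cc2ccoc2)c1 | intermediate
20 | [5-(furan-3-ylmethyl)furan-3-yl]methanol | OCc1coc(Cc2ccoc2)c1 | intermediate
21 | 4-(bromomethyl)-2-(furan-3-ylmethyl)furan | BrCc1coc(Cc2ccoc2)c1 | intermediate
22 | 3-[5-(furan-3-ylmethyl)furan-3-yl]propanenitrile | N#CCCc1coc(Cc2ccoc2)c1 | intermediate
23 | N-(diisobutylalumanyl)-3-[5-(furan-3-ylmethyl)furan-3-yl]propan-1-imine | CC(C)C[Al](CC(C)C)N=CCCc1coc(Cc2ccoc2)c1 | intermediate
24 | 3-[5-(furan-3-ylmethyl)furan-3-yl]propanal | O=CCCc1coc(Cc2ccoc2)c1 | intermediate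
25 | (2E)-5-[5-(furan-3-ylmethyl)furan-3-yl]-2-methylpent-2-enal | O=C/C(C)=C/CCc1coc(Cc2ccoc2)c1 | intermediate
26 | 2-(furan-3-ylmethyl)-4-[(3E)-4-methylhexa-3,5-dienyl]furan | C=C/C(C)=C/CCc1coc(Cc2ccoc2)c1 | intermediate
27 | (5Z)-5-[(2S,4E,6E)-9-[5-(furan-3-ylmethyl)furan-3-yl]-2,6-dimethylnona-4,6-dienylidene]-4-methoxy-3-methylfuran-2(5H)-one | CC1=C(OC)/C(=C/[C@@H](C)C/C=C/C(C)=C/CCc2coc(Cc3ccoc3)c2)OC1=O | intermediate
28 | (5Z)-5-[(2S,4E,6E)-9-[5-(furan-3-ylmethyl)furan-3-yl]-2,6-dimethylnona-4,6-dienylidene]-4-hydroxy-3-methylfuran-2(5H)-one (CNP0222779.1) | CC1=C(O)/C(=C/[C@@H](C)C/C=C/C(C)=C/CCc2coc(Cc3ccoc3)c2)OC1=O | target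

**Count and risks**

Total step count: 16. Longest linear sequence: 10 steps (steps 7 to 16, from furan-3-ylmethanol). The side-chain branch (steps 1, 2, 3, 5, 6) and the squarate branch (step 4) join it at step 15.

Steps most likely to fail:

1. Step 15. The catalyst may also engage the diene at its internal alkene, the new C4′=C5′ alkene may form as an E/Z mixture, and homodimerisation of 14 may consume material. The fallback moves the union to the C5′–C6′ bond and sets out from 14 and 24. Cross-metathesis of 14 with vinylboronic acid pinacol ester (same ruthenium catalyst, CH2Cl2, 40 °C) should give the pinacol (E)-alkenylboronate F1. Aldehyde 24 with CBr4 and PPh3 (CH2Cl2, 0 °C) should give the 1,1-dibromoalkene F2. Suzuki–Miyaura coupling of the two (Pd(PPh3)4, aq. K3PO4, THF, rt) is expected to take place only at the bromide trans to the alkyl chain and to give the (6′Z)-6′-bromodiene F3. Negishi methylation with retention (Me2Zn, Pd[P(t-Bu)3]2, THF, 0 °C) then returns to the route at 27.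

2. Step 6. Tetravalent lead may attack the terminal alkene, the alkoxy radical may abstract the allylic hydrogen instead of fragmenting, or loss of AcOH may be incomplete or not fully Z-selective. The fallback keeps the four-to-five ring expansion of the same precursor but separates it from the oxidation; it sets out from 12. Heating in p-xylene at 138 °C should open the cyclobutenone to the hydroxyvinylketene, which lactonises to 4-methoxy-3-methyl-5-[(2S)-2-methylpent-4-enyl]furan-2(5H)-one F4. Deprotonation at C5 (LiN(i-Pr)2, THF, −78 °C) and trapping with PhSeBr should give the 5-(phenylselanyl) lactone F5. Oxidation with H2O2 (CH2Cl2, 0 °C) to the selenoxide F6 and syn elimination toward C1′ returns to the route at 14, with a trace of iodine available to equilibrate to the Z isomer if needed.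

3. Step 16. The thiolate may add to or isomerise the polyene, and the free tetronic acid with its acid-sensitive bisfuran may degrade during unmasking and acidification. The fallback changes the order of events so that the diene and the bisfuran never meet the thiolate; it sets out from 14. Demethylation of 14 (n-PrSLi, HMPA, rt) should give the tetronic acid (5Z)-4-hydroxy-3-methyl-5-[(2S)-2-methylpent-4-enylidene]furan-2(5H)-one F7. Silylation (i-Pr3SiOSO2CF3, 2,6-lutidine, CH2Cl2, −78 °C) should give its triisopropylsilyl ether F8. Cross-metathesis of F8 with 26 under the conditions of step 15 should give the silyl ether of the target F9, and Et3N·3HF (THF, 0 °C) then returns to the route at 28.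

**Further compounds**

F1 | step 15 | (5Z)-4-methoxy-3-methyl-5-[(2S,4E)-2-methyl-5-(4,4,5,5-tetramethyl-1,3,2-dioxaborolan-2-yl)pent-4-enylidene]furan-2(5H)-one | CC1=C(OC)/C(=C/[C@@H](C)C/C=C/B2OC(C)(C)C(C)(C)O2)OC1=O
F2 | step 15 | 4-(4,4-dibromobut-3-enyl)-2-(furan-3-ylmethyl)furan | BrC(Br)=CCCc1coc(Cc2ccoc2)c1
F3 | step 15 | (5Z)-5-[(2S,4E,6Z)-6-bromo-9-[5-(furan-3-ylmethyl)furan-3-yl]-2-methylnona-4,6-dienylidene]-4-methoxy-3-methylfuran-2(5H)-one | CC1=C(OC)/C(=C/[C@@H](C)C/C=C/C(Br)=C/CCc2coc(Cc3ccoc3)c2)OC1=O
F4 | step 6 | 4-methoxy-3-methyl-5-[(2S)-2-methylpent-4-enyl]furan-2(5H)-one (C5 epimers) | CC1=C(OC)C(C[C@@H](C)CC=C)OC1=O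
F5 | step 6 | 4-methoxy-3-methyl-5-[(2S)-2-methylpent-4-enyl]-5-(phenylselanyl)furan-2(5H)-one (C5 epimers) | CC1=C(OC)C([Se]c2ccccc2)(C[C@@H](C)CC=C)OC1=O
F6 | step 6 | 4-methoxy-3-methyl-5-[(2S)-2-methylpent-4-enyl]-5-(phenylseleninyl)furan-2(5H)-one | CC1=C(OC)C([Se](=O)c2ccccc2)(C[C@@H](C)CC=C)OC1=O
F7 | step 16 | (5Z)-4-hydroxy-3-methyl-5-[(2S)-2-methylpent-4-enylidene]furan-2(5H)-one | CC1=C(O)/C(=C/[C@@H](C)CC=C)OC1=O
F8 | step 16 | (5Z)-3-methyl-5-[(2S)-2-methylpent-4-enylidene]-4-[tri(propan-2-yl)silyloxy]furan-2(5H)-one | CC1=C(O[Si](C(C)C)(C(C)C)C(C)C)/C(=C/[C@@H](C)CC=C)OC1=O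
F9 | step 16 | (5Z)-5-[(2S,4E,6E)-9-[5-(furan-3-ylmethyl)furan-3-yl]-2,6-dimethylnona-4,6-dienylidene]-3-methyl-4-[tri(propan-2-yl)silyloxy]furan-2(5H)-one | CC1=C(O[Si](C(C)C)(C(C)C)C(C)C)/C(=C/[C@@H](C)C/C=C/C(C)=C/CCc2coc(Cc3ccoc3)c2)OC1=O
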